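Readings and results stem from a simulated flask with constants of no real substance; the scatter is artificial.

A leftover first: after 90.0 min in the west run, 89.9% of the charge is not read as mono adduct, so I count mono adduct in moles per litre, not as a percentage of the charge.

| setting | west | north-west | south | flask |
|---|---|---|---|---|
| solid substrate | 0.049 M | 0.049 M | 0.025 M | 0.049 M |
| coupling partner | 0.10 M | 0.22 M | 0.15 M | 0.150 M |
| remark | run made earlier | run made earlier | run made earlier |  |
| time |  |  |  | 80 min |

| run | time / min | mono adduct / % |
|---|---|---|
| west | 15.0 | 0.7 |
| west | 30.0 | 2.0 |
| west | 40.0 | 5.3 |
| west | 60.0 | 6.8 |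
| west | 80.0 | 8.5 |
| west | 90.0 | 10.1 |
| north-west | 5.00 | 0.4 |
| north-west | 15.0 | 1.7 |
| north-west | 25.0 | 2.3 |
| north-west | 40.0 | 4.0 |
| north-west | 60.0 | 6.1 |
| north-west | 80.0 | 7.4 |
| north-west | 90.0 | 8.8 |
| south | 8.00 | 0 |
| south | 25.0 | 5.5 |
| south | 40.0 | 8.6 |
| south | 60.0 | 12.5 |
| south | 90.0 | 17.5 |

(standard deviation of a reading: 1 percentage point)

- given per volume of solution although it is solid: solid substrate
- at the start none of the solid substrate is in solution

- equivalents of coupling partner to solid substrate, everything else as given, that leave most mono adduct at 80 min
- the amount of mono adduct then, in percent of the solid substrate charged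
- the amount of mono adduct with the amounts as given

The shortest rung is the start-up, and the readings do not resolve it: the south run reads 0% at 8.00 min, but with a scatter of 1 percentage point that single reading does not show a lag, so I set none in my reckoning.

The middle rung is a steady climb. At 90.0 min the readings give 0.0550 mM/min in the west run and 0.0479 mM/min in the north-west run, with 0.10 M and 0.22 M of coupling partner. The south run, with half the solid substrate of the west run, gives 0.0486 mM/min. Their mean, 0.0505 mM/min, is my molar make rate, mono adduct concentration over elapsed time, an apparent zero-order rate. The comparison barely drifts: south over west reads 0.938 at 60.0 min and 0.884 at 90.0 min.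

The longest rung is the time this rate needs to match the charge, 970 min. That is far longer than 80 min, so I reckon the flask still on the middle rung and expect 8.25%.

The forecast gives 8% (7.2% to 8.9%), slightly below mine, on the ground that “Halving the solid therefore doubles the percent yield but leaves the concentration unchanged”. It puts the optimum at 1.6 equiv (0.7 equiv to 2.7 equiv) with 9%. I add no optimum of my own, as the lowest run stands at 2.04 equivalents.

The flask gives 8.56%, and its optimum is 8.91% at 1.89 equiv, a factor 1.18 above the forecast's equivalents.

    solid substrate ⇌ starting material, rate k1*(cs1 - [starting material]) while solid is left; crystals form when [starting material] > cs1 (solubility = 19.0 mM, k = 0.00900 /min)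
    starting material + coupling partner → other mono adduct (k = 1.25 /M/min)
    starting material + mono adduct → side product (k = 1.01 /M/min)
    coupling partner + mono adduct → double product (k = 0.0506 /M/min)
    coupling partner + other mono adduct → double product (k = 0.338 /M/min)
    starting material + coupling partner → mono adduct (k = 0.970 /M/min)

With 72.8% of the charge still solid at 80.0 min, the flask's own make rate is 0.0524 mM/min. A neighbour flask charged with 0.12 M of solid substrate comes, at my 0.0505 mM/min, to 3.37% of its charge, and that neighbour gives 3.50%.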